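**Retrosynthetic overview**
1. Target ⇐ a ring A adduct whose C-4 carries CHO (future C-19 methyl) and CH2OTBS (future C-18 acid); the end game is deoxygenation, ester reduction, acetylation and oxidation.
2. Key disconnection: ring A, C-4, C-5 and the C-1(10) olefin come from one catalyst-controlled endo Diels–Alder reaction between a ring B 1-vinylcyclohexene and 2-(silyloxymethyl)acrolein (no Robinson annulation, no decalone).
3. Diene ⇐ hindered ring B ketone by enol triflate formation and Stille vinylation; E side chain ⇐ methyl ketone by Horner–Wadsworth–Emmons olefination.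
4. C-8 and C-9 ⇐ Cu-catalysed asymmetric conjugate methylation of 2-methylcyclohexenone, then anti Mukaiyama–Michael addition to methyl vinyl ketone.
5. Ring order: ring B is bought as 2-methylcyclohexenone; ring A is the only ring formed, by the cycloaddition.

Assumption: positions are given in ent-halimane numbering (C-4 bears C-18 and C-19, C-9 the side chain); purchased one-step reagents, carbon donors such as methyl vinyl ketone included, stand on the reagent line with SMILES and carry no number.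

**Route**

Step 1
Reactants: 1 2-methylcyclohex-2-en-1-one
Product: 3 trimethyl{[(3R)-2,3-dimethylcyclohex-1-en-1-yl]oxy}silane, via aluminium enolate 2 (not isolated)
Conditions: Me3Al, Cu(O2CC4H3S) (2 mol %), (R,S,S)-BINOL N,N-bis(1-phenylethyl)phosphoramidite (4 mol %), Et2O, −30 °C; then TMSOTf, THF, −30 → 0 °C
Reagents that add atoms: trimethylaluminium C[Al](C)C; trimethylsilyl trifluoromethanesulfonate C[Si](C)(C)OS(=O)(=O)C(F)(F)F
Why: Cu-catalysed asymmetric conjugate addition in which the ligand antipode is chosen to deliver methyl to the Re face of C-3 (future C-8, R), and the aluminium enolate is O-silylated regiospecifically.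

Step 2
Reactants: 3 trimethyl{[(3R)-2,3-dimethylcyclohex-1-en-1-yl]oxy}silane
Product: 4 (2S,3R)-2,3-dimethyl-2-(3-oxobutyl)cyclohexan-1-one
Conditions: BF3·OEt2, i-PrOH, CH2Cl2, −78 °C
Reagents that add atoms: methyl vinyl ketone C=CC(C)=O
Why: Mukaiyama–Michael addition in which the BF3-activated enone is attacked by C-2 of the silyl enol ether anti to the pseudoaxial C-3 methyl (A(1,2) strain), giving the quaternary C-9 with the two methyls cis while i-PrOH takes up the silyl group.

Step 3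
Reactants: 4 (2S,3R)-2,3-dimethyl-2-(3-oxobutyl)cyclohexan-1-one
Product: 5 ethyl (2E)-5-[(1S,2R)-1,2-dimethyl-6-oxocyclohexyl]-3-methylpent-2-enoate
Conditions: NaH, THF, 0 → 50 °C (phosphonate anion preformed); minor Z isomer removed on SiO2
Reagents that add atoms: triethyl phosphonoacetate CCOC(=O)CP(=O)(OCC)OCC
Why: Horner–Wadsworth–Emmons olefination reacts only at the unhindered methyl ketone (the ring ketone is neopentyl) and gives the E enoate as the major isomer (about 6:1 expected).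

Step 4
Reactants: 5 ethyl (2E)-5-[(1S,2R)-1,2-dimethyl-6-oxocyclohexyl]-3-methylpent-2-enoate
Product: 6 ethyl (2E)-5-[(1S,6R)-1,6-dimethyl-2-{[(trifluoromethyl)sulfonyl]oxy}cyclohex-2-en-1-yl]-3-methylpent-2-enoate
Conditions: Tf2O, 2,6-di-tert-butyl-4-methylpyridine, CH2Cl2, 0 °C → rt
Reagents that add atoms: trifluoromethanesulfonic anhydride O=S(=O)(OS(=O)(=O)C(F)(F)F)C(F)(F)F
Why: Enol triflate formation without anionic intermediates; the ketone can enolise only toward C-5 because C-9 is quaternary, so one regioisomer forms and the enoate is untouched.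

Step 5
Reactants: 6 ethyl (2E)-5-[(1S,6R)-1,6-dimethyl-2-{[(trifluoromethyl)sulfonyl]oxy}cyclohex-2-en-1-yl]-3-methylpent-2-enoate
Product: 7 ethyl (2E)-5-[(1S,6R)-2-ethenyl-1,6-dimethylcyclohex-2-en-1-yl]-3-methylpent-2-enoate
Conditions: Pd(PPh3)4 (5 mol %), LiCl, THF, reflux
Reagents that add atoms: tributyl(vinyl)stannane C=C[Sn](CCCC)(CCCC)CCCC
Why: Stille coupling (oxidative addition of the vinyl triflate to zerovalent palladium, transmetalation, reductive elimination) gives the diene, which the quaternary C-9 biases toward the s-cis form.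

Step 6
Reactants: 8 2-methylidenepropane-1,3-diol
Product: 9 2-({[tert-butyl(dimethyl)silyl]oxy}methyl)prop-2-en-1-ol
Conditions: imidazole, THF, 0 °C → rt (8 in threefold excess)
Reagents that add atoms: tert-butyldimethylsilyl chloride CC(C)(C)[Si](C)(C)Cl
Why: Statistical monosilylation of a symmetric diol used in excess (substitution at silicon).

Step 7
Reactants: 9 2-({[tert-butyl(dimethyl)silyl]oxy}methyl)prop-2-en-1-ol
Product: 10 2-({[tert-butyl(dimethyl)silyl]oxy}methyl)prop-2-enal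
Conditions: MnO2, CH2Cl2, rt
Reagents that add atoms: none
Why: Selective allylic alcohol oxidation by MnO2 gives the enal and leaves the silyl ether alone.

Step 8
Reactants: 7 ethyl (2E)-5-[(1S,6R)-2-ethenyl-1,6-dimethylcyclohex-2-en-1-yl]-3-methylpent-2-enoate; 10 2-({[tert-butyl(dimethyl)silyl]oxy}methyl)prop-2-enal
Product: 11 ethyl (13E)-18-[(tert-butyldimethylsilyl)oxy]-19-oxo-ent-halima-1(10),13-dien-15-oate (4R,5S,8R,9S)
Conditions: (R)-o-tolyl-CBS oxazaborolidine C24H24BNO (20 mol %), HN(SO2CF3)2 (18 mol %), CH2Cl2, −78 → −40 °C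
Reagents that add atoms: none
Why: Lewis-acid-catalysed Diels–Alder reaction in which the vinyl terminus bonds to the enal β-carbon (ortho regiochemistry), the boron-bound formyl group sits endo with the larger CH2OTBS exo, and the (R)-oxazaborolidinium blocks one enal face so that the diene bonds to the face on which CHO, =CH2 and CH2OTBS run counterclockwise, which sets C-4 (R) and C-5 (S, H-5 cis to CH2OTBS) and leaves the C-1(10) double bond.

Step 9
Reactants: 11 ethyl (13E)-18-[(tert-butyldimethylsilyl)oxy]-19-oxo-ent-halima-1(10),13-dien-15-oate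
Product: 12 ethyl (13E)-18-[(tert-butyldimethylsilyl)oxy]-19-[(E)-2-tosylhydrazinylidene]-ent-halima-1(10),13-dien-15-oate (4S,5S,8R,9S)
Conditions: TsNHNH2, THF, 4 Å MS, rt
Reagents that add atoms: p-toluenesulfonyl hydrazide Cc1ccc(cc1)S(=O)(=O)NN
Why: Condensation of the non-enolisable aldehyde gives the E tosylhydrazone without touching any stereocentre.

Step 10
Reactants: 12 ethyl (13E)-18-[(tert-butyldimethylsilyl)oxy]-19-[(E)-2-tosylhydrazinylidene]-ent-halima-1(10),13-dien-15-oate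
Product: 15 ethyl (13E)-18-[(tert-butyldimethylsilyl)oxy]-ent-halima-1(10),13-dien-15-oate (4S,5S,8R,9S), via N-boryl hydrazide 13 (not isolated), via alkyldiazene 14 (not isolated)
Conditions: catecholborane, CHCl3, 0 °C; then NaOAc·3H2O, reflux
Reagents that add atoms: none
Why: Kabalka variant of the Caglioti reduction (hydroboration of C=N, acetate-induced loss of sulfinate, loss of N2 from the diazene) turns CH=N into the C-19 methyl while the enoate, silyl ether and quaternary C-4 stay intact.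

Step 11
Reactants: 15 ethyl (13E)-18-[(tert-butyldimethylsilyl)oxy]-ent-halima-1(10),13-dien-15-oate
Product: 17 (13E)-18-[(tert-butyldimethylsilyl)oxy]-ent-halima-1(10),13-dien-15-ol, via enal 16 (not isolated)
Conditions: i-Bu2AlH (2.5 equiv), CH2Cl2, −78 °C; aq. KNaC4H4O6
Reagents that add atoms: none
Why: 1,2-Reduction of the conjugated ester by i-Bu2AlH gives the allylic alcohol with the E geometry retained.

Step 12
Reactants: 17 (13E)-18-[(tert-butyldimethylsilyl)oxy]-ent-halima-1(10),13-dien-15-ol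
Product: 18 (13E)-18-[(tert-butyldimethylsilyl)oxy]-ent-halima-1(10),13-dien-15-yl acetate
Conditions: Ac2O, pyridine, DMAP (cat.), CH2Cl2, 0 °C → rt
Reagents that add atoms: acetic anhydride CC(=O)OC(C)=O
Why: DMAP-catalysed acylation of the primary allylic alcohol.

Step 13
Reactants: 18 (13E)-18-[(tert-butyldimethylsilyl)oxy]-ent-halima-1(10),13-dien-15-yl acetate
Product: 19 (13E)-18-hydroxy-ent-halima-1(10),13-dien-15-yl acetate
Conditions: HF·pyridine, pyridine/THF, 0 °C → rt
Reagents that add atoms: none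
Why: Fluoride-driven desilylation (Si–F bond formation) frees the neopentyl C-18 alcohol under conditions that leave the allylic acetate in place.

Step 14
Reactants: 19 (13E)-18-hydroxy-ent-halima-1(10),13-dien-15-yl acetate
Product: 21 15-acetoxy-ent-halima-1(10),13E-dien-18-oic acid (4S,5S,8R,9S; CNP0276297.1), via aldehyde 20 (not isolated)
Conditions: Dess–Martin periodinane (C13H13IO8), CH2Cl2, rt; then NaClO2, NaH2PO4, 2-methylbut-2-ene, t-BuOH/H2O, rt
Reagents that add atoms: sodium chlorite [Na+].[O-]Cl=O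
Why: Dess–Martin oxidation to the non-enolisable aldehyde followed by Pinnick oxidation gives the acid, with 2-methylbut-2-ene scavenging HOCl so that both trisubstituted olefins and the acetate survive.

**Compound list**
1 | 2-methylcyclohex-2-en-1-one | CC1=CCCCC1=O | starting material
2 | dimethyl{[(3R)-2,3-dimethylcyclohex-1-en-1-yl]oxy}alumane | CC1=C(O[Al](C)C)CCC[C@H]1C | intermediate
3 | trimethyl{[(3R)-2,3-dimethylcyclohex-1-en-1-yl]oxy}silane | CC1=C(O[Si](C)(C)C)CCC[C@H]1C | intermediate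
4 | (2S,3R)-2,3-dimethyl-2-(3-oxobutyl)cyclohexan-1-one | CC(=O)CC[C@]1(C)C(=O)CCC[C@H]1C | intermediate
5 | ethyl (2E)-5-[(1S,2R)-1,2-dimethyl-6-oxocyclohexyl]-3-methylpent-2-enoate | CCOC(=O)/C=C(\C)CC[C@]1(C)C(=O)CCC[C@H]1C | intermediate
6 | ethyl (2E)-5-[(1S,6R)-1,6-dimethyl-2-{[(trifluoromethyl)sulfonyl]oxy}cyclohex-2-en-1-yl]-3-methylpent-2-enoate | CCOC(=O)/C=C(\C)CC[C@]1(C)C(OS(=O)(=O)C(F)(F)F)=CCC[C@H]1C | intermediate
7 | ethyl (2E)-5-[(1S,6R)-2-ethenyl-1,6-dimethylcyclohex-2-en-1-yl]-3-methylpent-2-enoate | CCOC(=O)/C=C(\C)CC[C@]1(C)C(C=C)=CCC[C@H]1C | intermediate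
8 | 2-methylidenepropane-1,3-diol | C=C(CO)CO | starting material
9 | 2-({[tert-butyl(dimethyl)silyl]oxy}methyl)prop-2-en-1-ol | C=C(CO)CO[Si](C)(C)C(C)(C)C | intermediate
10 | 2-({[tert-butyl(dimethyl)silyl]oxy}methyl)prop-2-enal | C=C(C=O)CO[Si](C)(C)C(C)(C)C | intermediate
11 | ethyl (13E)-18-[(tert-butyldimethylsilyl)oxy]-19-oxo-ent-halima-1(10),13-dien-15-oate (4R,5S,8R,9S; CHO cis to C-6, H-5 cis to CH2OTBS) | CCOC(=O)/C=C(\C)CC[C@]1(C)C2=CCC[C@](C=O)(CO[Si](C)(C)C(C)(C)C)[C@H]2CC[C@H]1C | intermediate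
12 | (E)-tosylhydrazone of 11 at C-19 (4S,5S,8R,9S) | CCOC(=O)/C=C(\C)CC[C@]1(C)C2=CCC[C@](/C=N/NS(=O)(=O)c3ccc(C)cc3)(CO[Si](C)(C)C(C)(C)C)[C@H]2CC[C@H]1C | intermediate
13 | N-(1,3,2-benzodioxaborol-2-yl)-N′-tosyl hydrazide of the C-19 methylene compound | CCOC(=O)/C=C(\C)CC[C@]1(C)C2=CCC[C@](CN(B3Oc4ccccc4O3)NS(=O)(=O)c3ccc(C)cc3)(CO[Si](C)(C)C(C)(C)C)[C@H]2CC[C@H]1C | intermediate
14 | C-19 alkyldiazene | CCOC(=O)/C=C(\C)CC[C@]1(C)C2=CCC[C@](CN=N)(CO[Si](C)(C)C(C)(C)C)[C@H]2CC[C@H]1C | intermediate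
15 | ethyl (13E)-18-[(tert-butyldimethylsilyl)oxy]-ent-halima-1(10),13-dien-15-oate (4S,5S,8R,9S) | CCOC(=O)/C=C(\C)CC[C@]1(C)C2=CCC[C@](C)(CO[Si](C)(C)C(C)(C)C)[C@H]2CC[C@H]1C | intermediate
16 | (13E)-18-[(tert-butyldimethylsilyl)oxy]-ent-halima-1(10),13-dien-15-al | O=C/C=C(\C)CC[C@]1(C)C2=CCC[C@](C)(CO[Si](C)(C)C(C)(C)C)[C@H]2CC[C@H]1C | intermediate
17 | (13E)-18-[(tert-butyldimethylsilyl)oxy]-ent-halima-1(10),13-dien-15-ol | OC/C=C(\C)CC[C@]1(C)C2=CCC[C@](C)(CO[Si](C)(C)C(C)(C)C)[C@H]2CC[C@H]1C | intermediate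
18 | (13E)-18-[(tert-butyldimethylsilyl)oxy]-ent-halima-1(10),13-dien-15-yl acetate | CC(=O)OC/C=C(\C)CC[C@]1(C)C2=CCC[C@](C)(CO[Si](C)(C)C(C)(C)C)[C@H]2CC[C@H]1C | intermediate
19 | (13E)-18-hydroxy-ent-halima-1(10),13-dien-15-yl acetate | CC(=O)OC/C=C(\C)CC[C@]1(C)C2=CCC[C@](C)(CO)[C@H]2CC[C@H]1C | intermediate
20 | (13E)-18-oxo-ent-halima-1(10),13-dien-15-yl acetate | CC(=O)OC/C=C(\C)CC[C@]1(C)C2=CCC[C@](C)(C=O)[C@H]2CC[C@H]1C | intermediate
21 | 15-acetoxy-ent-halima-1(10),13E-dien-18-oic acid (4S,5S,8R,9S) | CC(=O)OC/C=C(\C)CC[C@]1(C)C2=CCC[C@](C)(C(=O)O)[C@H]2CC[C@H]1C | target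

**Totals**
Total step count: 14. Longest linear sequence: 12 (steps 1–5 and 8–14).

**Three steps most likely to fail**

Step 8 (Diels–Alder). The chiral diene has almost no intrinsic facial bias, because the two half-chairs of ring B are close in energy. C-5 therefore depends on the catalyst overriding the substrate, and the catalyst antipode was chosen from the pre-transition-state model, not from a test reaction. The ortho regiochemistry next to the quaternary C-9 is a second uncertainty. The fallback sets out from triflate 6 and comes back at adduct 11; it replaces the cycloaddition by a Claisen ring contraction that relays a reagent-set carbinol to C-4 and C-5. CrCl2/NiCl2 coupling of 6 with methyl 5-oxopentanoate, in the presence of a chiral sulfonamide ligand, gives the (S)-hydroxy ester F1, which is lactonised (PPTS, toluene) to the δ-lactone F2. LiN(i-Pr)2 followed by monomeric CH2O gives the hydroxymethyl lactone F3, and TBSCl/imidazole gives its silyl ether F4. LiN(i-Pr)2 with in-situ TMSCl gives the cyclic silyl ketene acetal F5. At 110 °C in toluene this rearranges through the enforced boat transition state to the trimethylsilyl ester F6; the carbinol configuration fixes C-5, and the former lactone carbonyl ends cis to C-6, where 11 has its formyl group. (COCl)2 with catalytic DMF converts F6 into the acid chloride F7, and LiAlH(Ot-Bu)3 at −78 °C reduces it to 11.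

Step 2 (Mukaiyama–Michael). A quaternary centre is made next to a tertiary one under Lewis acid, where enone polymerisation, protodesilylation of 3 or eroded anti selectivity can cut the yield. The fallback sets out from 3 and comes back at 4. MeLi (THF, 0 °C) cleaves 3 to the lithium enolate F8, which is alkylated anti to the C-3 methyl with 1,3-dichlorobut-2-ene (an allylic chloride, the Wichterle reagent) to the vinyl chloride F9; its chloroalkene is an E/Z mixture of no consequence. Hg(OAc)2 in HCO2H then hydrolyses the vinyl chloride to the methyl ketone 4.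

Step 10 (hydrazone to methyl). Hydride delivery to a neopentyl C=N beside a quaternary carbon can stall or stop at the hydrazine. The fallback sets out from aldehyde 11 and comes back at 15. NaBH4 (MeOH, 0 °C) reduces only the aldehyde, giving the neopentyl alcohol F10. I2/PPh3/imidazole (toluene, 80 °C) gives the neopentyl iodide F11, and Bu3SnH/AIBN (benzene, 80 °C) removes iodine by a radical chain to give 15.

**Further compounds**
F1 | step 8 | methyl (5S)-5-hydroxy-5-{(5R,6S)-6-[(3E)-5-ethoxy-3-methyl-5-oxopent-3-en-1-yl]-5,6-dimethylcyclohex-1-en-1-yl}pentanoate | CCOC(=O)/C=C(\C)CC[C@]1(C)C([C@@H](O)CCCC(=O)OC)=CCC[C@H]1C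
F2 | step 8 | ethyl (2E)-5-{(1S,6R)-1,6-dimethyl-2-[(2S)-6-oxooxan-2-yl]cyclohex-2-en-1-yl}-3-methylpent-2-enoate | CCOC(=O)/C=C(\C)CC[C@]1(C)C([C@@H]2CCCC(=O)O2)=CCC[C@H]1C
F3 | step 8 | ethyl (2E)-5-{(1S,6R)-2-[(2S)-5-(hydroxymethyl)-6-oxooxan-2-yl]-1,6-dimethylcyclohex-2-en-1-yl}-3-methylpent-2-enoate (both epimers at the lactone α-carbon) | CCOC(=O)/C=C(\C)CC[C@]1(C)C([C@@H]2CCC(CO)C(=O)O2)=CCC[C@H]1C
F4 | step 8 | ethyl (2E)-5-{(1S,6R)-2-[(2S)-5-({[tert-butyl(dimethyl)silyl]oxy}methyl)-6-oxooxan-2-yl]-1,6-dimethylcyclohex-2-en-1-yl}-3-methylpent-2-enoate (both epimers at the lactone α-carbon) | CCOC(=O)/C=C(\C)CC[C@]1(C)C([C@@H]2CCC(CO[Si](C)(C)C(C)(C)C)C(=O)O2)=CCC[C@H]1C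
F5 | step 8 | ethyl (2E)-5-{(1S,6R)-2-[(2S)-5-({[tert-butyl(dimethyl)silyl]oxy}methyl)-6-[(trimethylsilyl)oxy]-3,4-dihydro-2H-pyran-2-yl]-1,6-dimethylcyclohex-2-en-1-yl}-3-methylpent-2-enoate | CCOC(=O)/C=C(\C)CC[C@]1(C)C([C@@H]2CCC(CO[Si](C)(C)C(C)(C)C)=C(O[Si](C)(C)C)O2)=CCC[C@H]1C
F6 | step 8 | 15-ethyl 19-trimethylsilyl (13E)-18-[(tert-butyldimethylsilyl)oxy]-ent-halima-1(10),13-diene-15,19-dioate (4R,5S,8R,9S) | CCOC(=O)/C=C(\C)CC[C@]1(C)C2=CCC[C@](C(=O)O[Si](C)(C)C)(CO[Si](C)(C)C(C)(C)C)[C@H]2CC[C@H]1C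
F7 | step 8 | ethyl (13E)-18-[(tert-butyldimethylsilyl)oxy]-19-chloro-19-oxo-ent-halima-1(10),13-dien-15-oate (4R,5S,8R,9S) | CCOC(=O)/C=C(\C)CC[C@]1(C)C2=CCC[C@](C(Cl)=O)(CO[Si](C)(C)C(C)(C)C)[C@H]2CC[C@H]1C
F8 | step 2 | lithium (3R)-2,3-dimethylcyclohex-1-en-1-olate | CC1=C(O[Li])CCC[C@H]1C
F9 | step 2 | (2S,3R)-2-(3-chlorobut-2-en-1-yl)-2,3-dimethylcyclohexan-1-one (chloroalkene E/Z mixture) | CC(Cl)=CC[C@]1(C)C(=O)CCC[C@H]1C
F10 | step 10 | ethyl (13E)-18-[(tert-butyldimethylsilyl)oxy]-19-hydroxy-ent-halima-1(10),13-dien-15-oate (4S,5S,8R,9S) | CCOC(=O)/C=C(\C)CC[C@]1(C)C2=CCC[C@](CO)(CO[Si](C)(C)C(C)(C)C)[C@H]2CC[C@H]1C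
F11 | step 10 | ethyl (13E)-18-[(tert-butyldimethylsilyl)oxy]-19-iodo-ent-halima-1(10),13-dien-15-oate (4R,5S,8R,9S) | CCOC(=O)/C=C(\C)CC[C@]1(C)C2=CCC[C@](CI)(CO[Si](C)(C)C(C)(C)C)[C@H]2CC[C@H]1C
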